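## The problem

The target is a trans-fused cyclopentane–cycloheptene (daucane type). Locants used throughout: C1 methyl-bearing ring-fusion carbon, C2–C3 ring methylenes, C4 isopropyl carbinol, C5 ring-fusion CH, C6 ester carbon, C7 methylene, C8(CH3)=C9 alkene, C10 allylic carbinol; β is the face of the C1 methyl. Five stereocentres (1S,4R,5S,6S,10R) lie on or next to the shared C1–C5 bond; C1 is quaternary and C4 is a tertiary carbinol. C1 can control C4, C5 and C6, because additions anti to its methyl give the 4α-isopropyl, 5α-hydrogen and 6α-oxygen that are needed. C10 is the exception: its hydroxyl is α and trans to the C1 methyl, whereas hydride addition to a C10 ketone is expected anti to that methyl and would give the 10β-epimer, so an inversion must be planned. The tertiary C4 alcohol (dehydration, cleavage next to a carbonyl), the allylic C10 alcohol (ionisation) and the aryl ester (base) call for mild late steps, and the three oxygens must be told apart so that only C6 is acylated. The absolute configuration has to come from a cheap chiral source. The enabling feature is that C1 and C5 each carry one arm of the seven-membered ring (C10 and C6) and C10 is oxygenated: C1–C10 and C5–C6 can be the two new bonds of an enone–enol ether [2+2] adduct, in which C6–C10 is shared by a cyclobutane and a cyclopentane, and breaking that bond merges both into the seven-membered ring while leaving C5=C6 for the C5 hydrogen and C6 oxygen.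

## Retrosynthesis

Target 22 is cut at the C10–O bond: it comes from chloroacetate 21, and 21 from the 10β-alcohol 20 by substitution with inversion. This is preferred to a direct reduction because hydride addition to enone 19 should occur anti to the C1 methyl and give 20, not 22. The forward reaction must be an SN2 process at a neopentyl-type allylic carbon, entered from the open α face.

Enone 19 is simplified by removing the C8=C9 double bond: it comes from alcohol 17 by oxidation through ketone 18 and dehydrogenation. Only C9 can be enolised (C1 is quaternary), so no regiochemical question arises. Alcohol 17 comes from silyl ether 16, and 16 is cut at the ester C–O bond into diol 14 and acid chloride 15; the secondary C6 hydroxyl is the only one that can be acylated.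

Diol 14 is cut at C5–H and C6–O, which leads back to alkene 13 by hydroboration–oxidation. A syn addition anti to the C1 methyl sets the trans ring fusion and the 6α-oxygen in one step, which no stepwise alternative does. The price is that C10 must be a protected alcohol at this point and C8=C9 must be absent, since a ketone would be reduced and a second trisubstituted alkene would compete; 13 is therefore the silyl ether of diol 12.

Diol 12 is cut at the C4–isopropyl bond into enedione 9 and isopropylmagnesium chloride 10, with keto carbinol 11 reduced in the same flask. The forward addition must choose the cyclopentenone carbonyl over the hindered C10 ketone and the face anti to the C1 methyl.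

Enedione 9 is reconnected at C6–C10 to the tricyclic cyclobutane 7. The C10 oxygen and the C5 mesylate are 1,3-related across the four-membered ring, which is the retron of a Grob fragmentation. The precursor is more complex in ring count but is made in one step; the forward reaction must break C6–C10 and not C1–C10.

Cyclobutane 7 is cut at C1–C10 and C5–C6 into enone 2 and silyl enol ether 6. This removes one ring, two skeletal bonds and four stereocentres, and leaves two five-membered rings. The forward [2+2] must be head-to-tail, exo, and anti to the C8 methyl of 6.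

Enone 2 is the mesylate of the commercial enolised dione 1. Enol ether 6 is made regiospecifically from enone 5 by 1,4-hydrosilylation; 5 comes from (R)-3-methylcyclopentanone 3 through its trimethylsilyl enol ether 4. The detour through 5 is chosen because direct enolisation of 3 gives two enol ethers that cannot be separated, whereas the two enones can.

## Roads not taken

Alternative 1: The five-membered ring is traced back to a cyclohexene, made by an asymmetric Diels–Alder reaction of a 2-methyl enal with a methyl-substituted butadiene under a chiral oxazaborolidinium Lewis acid. The adduct A1 carries C1 (quaternary, with a formyl arm) and C5 (with a silyloxymethyl arm) in the target configuration. Its merit is catalytic, direct control of the absolute configuration at the quaternary C1, which is more secure than the relay through a remote methyl in the chosen plan. Its weakness is that A1 contains neither ring of the target: the cyclohexene must be cleaved and re-closed to the cyclopentane, the seven-membered ring built from two one-carbon arms, and C4, C6 and C10 functionalised afterwards. The chosen plan sets against the better stereocontrol of A1 the formation of the quaternary centre, the seven-membered ring precursor and the C10 oxygen in two steps, and the fact that its minor diastereomer can be removed before C8 is erased.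

Alternative 2: The seven-membered ring is traced back to the six-membered ring of a trans-hydrindanone; C9 is inserted by oxidative opening of a siloxycyclopropane, and loss of HCl gives enone A2. A2 is the C4 triethylsilyl ether of compound 19, so the endgame, including the C10 inversion, would be the same. Its merits are a ring fusion and a C1 configuration fixed early by well-developed hydrindane chemistry (no facial question as in step 8) and a key step that delivers the C8=C9 enone directly. Its weakness is that the C4 carbinol, the C6 ester, the C8 methyl and a tetrasubstituted enol ether for cyclopropanation must all be in place on the hydrindane first, which makes a long linear sequence with a hindered cyclopropanation. In certainty this road is as good as or better than the chosen one; the chosen plan sets against it a much shorter access to the bicycle, at the cost of the regiochemical risk of step 5.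

Alternative 3: C1–C5 and C6–C7 are cut, and both rings close in one rhodium-catalysed [5+2] cycloaddition of an alkyne tethered to a siloxyvinylcyclopropane. The product A3 already holds the C4 carbinol, the quaternary C1 and the C5=C6 alkene, the same handle as in compound 13. Its merits are a catalytic, atom-economical closure of both rings and a C4 centre brought in from an enantioenriched carbinol, which avoids the facial question of step 6. Its weaknesses are that the oxygen emerges at C9 and not C10, so a carbonyl transposition is needed; that C1 must be set relative to C4 across the tether; and that the precursor needs many steps. The chosen plan sets against it the correct placement of the C10 oxygen from the outset and two cheap five-membered starting rings.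

Key step: step 4

Remark: compounds 12, 13, 14, 16 and 17 are carried as mixtures of C10 epimers, because this centre becomes a ketone again in step 11. "Dauc" names mean the 4-isopropyl-1,8-dimethyl bicycle with the locants above.

Step 1
Reactants: 1 2-hydroxy-3-methylcyclopent-2-en-1-one
Product: 2 2-(methanesulfonyloxy)-3-methylcyclopent-2-en-1-one
Conditions: MeSO2Cl, Et3N, CH2Cl2, 0 °C
Reagents that add atoms: methanesulfonyl chloride, CS(=O)(=O)Cl
Why: O-sulfonylation of the enolised 1,2-dione, an acidic enol that reacts at oxygen with sulfonyl chlorides.

Step 2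
Reactants: 3 (R)-3-methylcyclopentanone
Product: 5 (S)-4-methylcyclopent-2-en-1-one, via trimethylsilyl enol ether 4 (not isolated)
Conditions: LiN(i-Pr)2, Me3SiCl, THF, −78 °C; then Pd(OAc)2 (10 mol%), O2, DMSO, 25 °C
Reagents that add atoms: none
Why: Kinetic enolisation and silylation, then Saegusa–Ito oxidation; the regioisomeric enol ether gives achiral 3-methylcyclopent-2-en-1-one, which is removed by chromatography at this stage. The stereocentre is untouched; the descriptor changes from R to S only through the priority rules.

Step 3
Reactants: 5 (S)-4-methylcyclopent-2-en-1-one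
Product: 6 (R)-4-methyl-1-(triethylsilyloxy)cyclopentene
Conditions: Et3SiH, RhCl(PPh3)3 (0.5 mol%), THF, 50 °C
Reagents that add atoms: triethylsilane, CC[SiH](CC)CC
Why: Rhodium-catalysed 1,4-hydrosilylation of an enone with a monohydrosilane places the enol ether double bond between the former carbonyl and α-carbons only, so the C10=C6 enol ether forms as a single regioisomer.

Step 4
Reactants: 2 2-(methanesulfonyloxy)-3-methylcyclopent-2-en-1-one; 6 (R)-4-methyl-1-(triethylsilyloxy)cyclopentene
Product: 7 cis-anti-cis cyclobutane photoadduct (1R,5R,6R,8R,10R): 4-oxo 5-mesyloxy 10-triethylsilyloxy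
Conditions: hν (350 nm, Pyrex), 6 (4 equiv), CH2Cl2, −40 °C
Reagents that add atoms: none
Why: The triplet of enone 2 adds to the electron-rich enol ether 6 through 1,4-biradicals that collapse to the cyclobutane; the closest known reaction type is the intermolecular [2+2] photocycloaddition of cyclopentenones with silyl enol ethers, here with a 2-sulfonyloxy enone as a new member of the 2-oxygenated enone class. The four-membered ring is the only ring closed, and it closes intermolecularly by stepwise formation of C5–C6 and C1–C10. Head-to-tail regiochemistry (oxygen-bearing C10 to the β-carbon C1) follows from the polarity of the enol ether towards the excited enone. C1/C5 and C6/C10 are each necessarily cis, because a trans-fused four/five ring pair is too strained. The two five-membered rings end up anti across the cyclobutane because the exo approach avoids their methylene groups. The absolute configuration of C1, C5, C6 and C10 is relayed from the C8 methyl of 6, the enone adding to the cyclopentene face anti to it. The step needs this facial selectivity; because the methyl is remote it may be modest, so the reaction is run cold and the minor adduct, a diastereomer, is removed by chromatography before C8 is erased.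

Step 5
Reactants: 7 cis-anti-cis cyclobutane photoadduct
Product: 9 (1S,8R)-1,8-dimethyl five/seven bicycle with C4 and C10 ketones and C5=C6 (enedione), via cyclobutanolate 8 (not isolated)
Conditions: Bu4NF, THF, −40 to 0 °C
Reagents that add atoms: none
Why: Grob fragmentation of a cyclobutane-1,3-diol monosulfonate: the freed C10 alkoxide pushes, C6–C10 breaks, C5=C6 forms and mesylate leaves, and release of ring strain merges the four- and five-membered rings into the cycloheptanone. The α-keto mesylate cannot ionise, so the transition state should be carbanion-like and the bond to the secondary C6 should break in preference to the bond to the quaternary C1.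

Step 6
Reactants: 9 enedione; 10 isopropylmagnesium chloride
Product: 12 8βH-dauc-5-ene-4β,10-diol (1S,4R,8R; C10 epimers), via keto carbinol 11 (not isolated)
Conditions: CeCl3, THF, −78 °C; then NaBH4, MeOH, −78 to 0 °C
Reagents that add atoms: none
Why: Organocerium 1,2-addition to the cyclopentenone carbonyl C4, which is far less hindered than the C10 ketone next to the quaternary C1; attack anti to the pseudo-axial C1 methyl should give 4R (isopropyl α, hydroxyl β). NaBH4 added to the same flask then reduces the C10 ketone so that it passes through the hydroboration as a protected alcohol; its configuration does not matter.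

Step 7
Reactants: 12 8βH-dauc-5-ene-4β,10-diol
Product: 13 10-(triethylsilyloxy)-8βH-dauc-5-en-4β-ol (1S,4R,8R; C10 epimers)
Conditions: Et3SiCl, imidazole, DMF, 0 °C
Reagents that add atoms: chlorotriethylsilane, CC[Si](Cl)(CC)CC
Why: Silylation of the only secondary alcohol; the tertiary allylic C4 hydroxyl does not react with the silyl chloride under these conditions.

Step 8
Reactants: 13 10-(triethylsilyloxy)-8βH-dauc-5-en-4β-ol
Product: 14 10-(triethylsilyloxy)-5αH,8βH-daucane-4β,6α-diol (1S,4R,5S,6S,8R; C10 epimers)
Conditions: BH3·THF, THF, 0 to 25 °C; then NaOH, H2O2, 0 °C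
Reagents that add atoms: hydrogen peroxide, OO
Why: Hydroboration–oxidation: boron goes to the less substituted C6 and hydrogen to C5 in a syn addition from the α face, anti to the angular C1 methyl as in the hydroboration of steroidal 5-enes. This sets the trans ring fusion (5S) and the 6α-hydroxyl (6S) together.

Step 9
Reactants: 14 10-(triethylsilyloxy)-5αH,8βH-daucane-4β,6α-diol; 15 4-methoxybenzoyl chloride
Product: 16 6α-(4-methoxybenzoyloxy)-10-(triethylsilyloxy)-5αH,8βH-daucan-4β-ol (1S,4R,5S,6S,8R; C10 epimers)
Conditions: DMAP, pyridine, CH2Cl2, 25 °C
Reagents that add atoms: none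
Why: DMAP-catalysed acylation of the only free secondary alcohol; the tertiary C4 hydroxyl and the silyl ether are inert.

Step 10
Reactants: 16 6α-(4-methoxybenzoyloxy)-10-(triethylsilyloxy)-5αH,8βH-daucan-4β-ol
Product: 17 6α-(4-methoxybenzoyloxy)-5αH,8βH-daucane-4β,10-diol (1S,4R,5S,6S,8S; C10 epimers)
Conditions: HF·pyridine, pyridine, THF, 0 °C
Reagents that add atoms: none
Why: Fluoride cleavage of the triethylsilyl ether under buffered conditions that leave the aryl ester and the tertiary alcohol untouched.

Step 11
Reactants: 17 6α-(4-methoxybenzoyloxy)-5αH,8βH-daucane-4β,10-diol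
Product: 19 4β-hydroxy-6α-(4-methoxybenzoyloxy)-5αH-dauc-8-en-10-one (1S,4R,5S,6S), via C10 ketone 18 (not isolated)
Conditions: 2-iodoxybenzoic acid (3 equiv), DMSO, 25 then 70 °C
Reagents that add atoms: none
Why: 2-Iodoxybenzoic acid oxidises the alcohol to the ketone and then dehydrogenates it to the enone. C9 is the only enolisable position, so C8=C9 is the only enone possible; both C10 epimers converge and the C8 stereocentre is erased as planned.

Step 12
Reactants: 19 4β-hydroxy-6α-(4-methoxybenzoyloxy)-5αH-dauc-8-en-10-one
Product: 20 6α-(4-methoxybenzoyloxy)-5αH-dauc-8-ene-4β,10β-diol (1S,4R,5S,6S,10S)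
Conditions: NaBH4, CeCl3·7H2O, MeOH, −78 °C
Reagents that add atoms: none
Why: Luche 1,2-reduction: in the trans-fused enone the C1 methyl stands nearly perpendicular to the carbonyl plane on the β face, so hydride should add from the α face and give the 10β-alcohol, the C10 epimer of the target. The ester is not reduced.

Step 13
Reactants: 20 6α-(4-methoxybenzoyloxy)-5αH-dauc-8-ene-4β,10β-diol
Product: 21 10α-(chloroacetoxy)-6α-(4-methoxybenzoyloxy)-5αH-dauc-8-en-4β-ol (1S,4R,5S,6S,10R)
Conditions: PPh3, i-PrO2CN=NCO2i-Pr, ClCH2CO2H, toluene, 0 to 25 °C
Reagents that add atoms: chloroacetic acid, OC(=O)CCl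
Why: Mitsunobu inversion with an acid of low pKa, as used for hindered alcohols: the carboxylate enters from the open α face, anti to the C1 methyl, and turns 10S into 10R. The tertiary hydroxyl does not react, and C10 has no β-hydrogen for elimination.

Step 14
Reactants: 21 10α-(chloroacetoxy)-6α-(4-methoxybenzoyloxy)-5αH-dauc-8-en-4β-ol
Product: 22 6α-(4-methoxybenzoyloxy)-5αH-dauc-8-ene-4β,10α-diol (1S,4R,5S,6S,10R)
Conditions: thiourea, NaHCO3, EtOH, 50 °C
Reagents that add atoms: none
Why: Selective removal of a chloroacetate by thiourea (S-alkylation, then cyclisation that releases the alcohol); the 4-methoxybenzoate, the allylic alcohol and the tertiary alcohol are untouched under these nearly neutral conditions.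

Compound list

1 | 2-hydroxy-3-methylcyclopent-2-en-1-one | CC1=C(O)C(=O)CC1 | starting material
2 | 2-(methanesulfonyloxy)-3-methylcyclopent-2-en-1-one | CC1=C(OS(C)(=O)=O)C(=O)CC1 | intermediate
3 | (R)-3-methylcyclopentanone | O=C1CC[C@@H](C)C1 | starting material
4 | (R)-4-methyl-1-(trimethylsilyloxy)cyclopentene | C[Si](C)(C)OC1=CC[C@@H](C)C1 | intermediate
5 | (S)-4-methylcyclopent-2-en-1-one | O=C1C=C[C@@H](C)C1 | intermediate
6 | (R)-4-methyl-1-(triethylsilyloxy)cyclopentene | CC[Si](CC)(CC)OC1=CC[C@@H](C)C1 | intermediate
7 | cis-anti-cis cyclobutane photoadduct (1R,5R,6R,8R,10R): 4-oxo, 5-mesyloxy, 10-triethylsilyloxy | O=C1CC[C@]2(C)[C@@]3(O[Si](CC)(CC)CC)C[C@H](C)C[C@H]3[C@]12OS(C)(=O)=O | intermediate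
8 | cyclobutanolate: C10 alcohol of 7, present as its tetrabutylammonium alkoxide | O=C1CC[C@]2(C)[C@@]3(O)C[C@H](C)C[C@H]3[C@]12OS(C)(=O)=O | intermediate
9 | (1S,8R)-1,8-dimethyl five/seven bicycle with C4 and C10 ketones and C5=C6 (enedione) | O=C1CC[C@]2(C)C(=O)C[C@H](C)CC=C12 | intermediate
10 | isopropylmagnesium chloride | CC(C)[Mg]Cl | starting material
11 | 4β-hydroxy-8βH-dauc-5-en-10-one (1S,4R,8R) | C1=C2[C@](O)(C(C)C)CC[C@]2(C)C(=O)C[C@H](C)C1 | intermediate
12 | 8βH-dauc-5-ene-4β,10-diol (1S,4R,8R; C10 epimers) | C1=C2[C@](O)(C(C)C)CC[C@]2(C)C(O)C[C@H](C)C1 | intermediate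
13 | 10-(triethylsilyloxy)-8βH-dauc-5-en-4β-ol (1S,4R,8R; C10 epimers) | C1=C2[C@](O)(C(C)C)CC[C@]2(C)C(O[Si](CC)(CC)CC)C[C@H](C)C1 | intermediate
14 | 10-(triethylsilyloxy)-5αH,8βH-daucane-4β,6α-diol (1S,4R,5S,6S,8R; C10 epimers) | O[C@H]1C[C@@H](C)CC(O[Si](CC)(CC)CC)[C@@]2(C)CC[C@@](O)(C(C)C)[C@H]12 | intermediate
15 | 4-methoxybenzoyl chloride | COc1ccc(C(=O)Cl)cc1 | starting material
16 | 6α-(4-methoxybenzoyloxy)-10-(triethylsilyloxy)-5αH,8βH-daucan-4β-ol (1S,4R,5S,6S,8R; C10 epimers) | COc1ccc(C(=O)O[C@H]2C[C@@H](C)CC(O[Si](CC)(CC)CC)[C@@]3(C)CC[C@@](O)(C(C)C)[C@H]23)cc1 | intermediate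
17 | 6α-(4-methoxybenzoyloxy)-5αH,8βH-daucane-4β,10-diol (1S,4R,5S,6S,8S; C10 epimers) | COc1ccc(C(=O)O[C@H]2C[C@@H](C)CC(O)[C@@]3(C)CC[C@@](O)(C(C)C)[C@H]23)cc1 | intermediate
18 | 4β-hydroxy-6α-(4-methoxybenzoyloxy)-5αH,8βH-daucan-10-one (1S,4R,5S,6S,8R) | COc1ccc(C(=O)O[C@H]2C[C@@H](C)CC(=O)[C@@]3(C)CC[C@@](O)(C(C)C)[C@H]23)cc1 | intermediate
19 | 4β-hydroxy-6α-(4-methoxybenzoyloxy)-5αH-dauc-8-en-10-one (1S,4R,5S,6S) | COc1ccc(C(=O)O[C@H]2CC(C)=CC(=O)[C@@]3(C)CC[C@@](O)(C(C)C)[C@H]23)cc1 | intermediate
20 | 6α-(4-methoxybenzoyloxy)-5αH-dauc-8-ene-4β,10β-diol (1S,4R,5S,6S,10S) | COc1ccc(C(=O)O[C@H]2CC(C)=C[C@H](O)[C@@]3(C)CC[C@@](O)(C(C)C)[C@H]23)cc1 | intermediate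
21 | 10α-(chloroacetoxy)-6α-(4-methoxybenzoyloxy)-5αH-dauc-8-en-4β-ol (1S,4R,5S,6S,10R) | COc1ccc(C(=O)O[C@H]2CC(C)=C[C@@H](OC(=O)CCl)[C@@]3(C)CC[C@@](O)(C(C)C)[C@H]23)cc1 | intermediate
22 | 6α-(4-methoxybenzoyloxy)-5αH-dauc-8-ene-4β,10α-diol (1S,4R,5S,6S,10R) | COc1ccc(C(=O)O[C@H]2CC(C)=C[C@@H](O)[C@@]3(C)CC[C@@](O)(C(C)C)[C@H]23)cc1 | target

Total step count: 14. Longest linear sequence: 13 steps (from 3 through steps 2 to 14).

Steps least certain to work

Step 4 (key step). Most likely to go wrong: unproductive photochemistry of the enol mesylate chromophore (sulfur–oxygen homolysis or decay without addition), together with weak facial discrimination by the remote C8 methyl. 2-Sulfonyloxy enones have not been used as partners, and the directing group is three bonds from the reacting alkene. Fallback: change the chromophore to the 2-acyloxy enone class and let the carboxylate be the nucleofuge. Setting out from 1, acetylation (Ac2O, Et3N, DMAP) gives 2-acetoxy-3-methylcyclopent-2-en-1-one F1. Irradiation of F1 with 6 gives the acetate cycloadduct F2, and Bu4NF opens F2 by the same fragmentation, returning to the route at 9.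

Step 5. Most likely to go wrong: cleavage of the wrong cyclobutane bond, C1–C10 instead of C6–C10. Both bonds are equally aligned with the C5–O bond, C1–C10 joins two fully substituted carbons, and its cleavage leads to a tetrasubstituted cyclopentenone. Fallback: remove the nucleofuge and cleave by β-carbon elimination at divalent palladium, which should form the secondary rather than the tertiary alkylpalladium. Setting out from 7, SmI2 (THF, MeOH, −78 °C) gives the des-mesyloxy ketone F3, and Bu4NF gives the cyclobutanol F4. Pd(OAc)2, pyridine and O2 in toluene at 80 °C then open F4 to 9 or to its β,γ-unsaturated isomer F5, which DBU brings into conjugation; the route is rejoined at 9.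

Step 6. Most likely to go wrong: poor facial discrimination at C4, with some addition to C10. C5 is trigonal at this stage, so the two faces of the C4 carbonyl differ only in the C1 methyl on one side and C10 on the other.

Step 8. Most likely to go wrong: addition of borane to the β face or low facial selectivity, because the α face of C5=C6 carries the C4 isopropyl group and C10 while the β face carries only the C1 methyl and the C4 oxygen. This would lead to the cis-fused 6β-series. Fallback: hydroxyl-directed epoxidation, radical opening and inversion. Setting out from 13, VO(acac)2 and t-BuOOH give the 5β,6β-epoxide F6, syn to the 4β-hydroxyl. Cp2TiCl (from Cp2TiCl2 and manganese) with 1,4-cyclohexadiene opens F6 to the tertiary C5 radical, which should take hydrogen on the α face and give the trans-fused 6β-alcohol F7. A Mitsunobu esterification of F7 with 4-methoxybenzoic acid inverts C6 and returns to the route at 16.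

Step 13. Most likely to go wrong: no substitution, or ionisation with loss of configuration, because C10 is allylic and flanked by the quaternary C1. Fallback: make the 10α-alcohol by oxidation from the open α face instead of by inversion. Setting out from 17, Dess–Martin periodinane gives 18, and KN(SiMe3)2 with PhNTf2 gives the enol triflate F8. Pd(OAc)2, PPh3, HCO2H and Bu3N reduce F8 to the 9-ene F9, and m-CPBA gives the 9α,10α-epoxide F10, anti to the C1 methyl. NaSePh opens F10 at C9 to the hydroxy selenide F11; H2O2 then gives the selenoxide, which eliminates syn towards the 8β-hydrogen and returns to the route at 22.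

Further compounds

F1 | step 4 | 2-acetoxy-3-methylcyclopent-2-en-1-one | CC(=O)OC1=C(C)CCC1=O
F2 | step 4 | cis-anti-cis cyclobutane photoadduct with C5 acetate in place of the mesylate | O=C1CC[C@]2(C)[C@@]3(O[Si](CC)(CC)CC)C[C@H](C)C[C@H]3[C@]12OC(C)=O
F3 | step 5 | cis-anti-cis tricyclic ketone with C5–H and C10 triethylsilyl ether | O=C1CC[C@]2(C)[C@@]3(O[Si](CC)(CC)CC)C[C@H](C)C[C@H]3[C@H]12
F4 | step 5 | cis-anti-cis tricyclic C10 cyclobutanol with C5–H | O=C1CC[C@]2(C)[C@@]3(O)C[C@H](C)C[C@H]3[C@H]12
F5 | step 5 | cis-fused 6-ene-4,10-dione (β,γ-unsaturated isomer of 9) | O=C1CC[C@]2(C)C(=O)C[C@H](C)C=C[C@H]12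
F6 | step 8 | 5β,6β-epoxy-10-(triethylsilyloxy)-8βH-daucan-4β-ol | C[C@@H]1C[C@H]2O[C@]23[C@](O)(C(C)C)CC[C@]3(C)C(O[Si](CC)(CC)CC)C1
F7 | step 8 | 10-(triethylsilyloxy)-5αH,8βH-daucane-4β,6β-diol | O[C@@H]1C[C@@H](C)CC(O[Si](CC)(CC)CC)[C@@]2(C)CC[C@@](O)(C(C)C)[C@H]12
F8 | step 13 | 4β-hydroxy-6α-(4-methoxybenzoyloxy)-5αH,8βH-dauc-9-en-10-yl trifluoromethanesulfonate | COc1ccc(C(=O)O[C@H]2C[C@@H](C)C=C(OS(=O)(=O)C(F)(F)F)[C@@]3(C)CC[C@@](O)(C(C)C)[C@H]23)cc1
F9 | step 13 | 6α-(4-methoxybenzoyloxy)-5αH,8βH-dauc-9-en-4β-ol | COc1ccc(C(=O)O[C@H]2C[C@@H](C)C=C[C@@]3(C)CC[C@@](O)(C(C)C)[C@H]23)cc1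
F10 | step 13 | 9α,10α-epoxy-6α-(4-methoxybenzoyloxy)-5αH,8βH-daucan-4β-ol | COc1ccc(C(=O)O[C@H]2C[C@@H](C)[C@H]4O[C@H]4[C@@]3(C)CC[C@@](O)(C(C)C)[C@H]23)cc1
F11 | step 13 | 6α-(4-methoxybenzoyloxy)-9β-(phenylselanyl)-5αH,8βH-daucane-4β,10α-diol | COc1ccc(C(=O)O[C@H]2C[C@@H](C)[C@H]([Se]c4ccccc4)[C@@H](O)[C@@]3(C)CC[C@@](O)(C(C)C)[C@H]23)cc1
A1 | alternative 1 | trans-1-formyl-1,4-dimethyl-6-(tert-butyldimethylsilyloxymethyl)cyclohex-3-ene | O=C[C@@]1(C)CC=C(C)C[C@@H]1CO[Si](C)(C)C(C)(C)C
A2 | alternative 2 | 6α-(4-methoxybenzoyloxy)-4β-(triethylsilyloxy)-5αH-dauc-8-en-10-one | COc1ccc(C(=O)O[C@H]2CC(C)=CC(=O)[C@@]3(C)CC[C@@](O[Si](CC)(CC)CC)(C(C)C)[C@H]23)cc1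
A3 | alternative 3 | bicyclic 5-ene with C4 triethylsilyl ether, quaternary C1 and C9 tert-butyldimethylsilyl enol ether | C[C@@H]1CC=C2[C@](O[Si](CC)(CC)CC)(C(C)C)CC[C@]2(C)C=C1O[Si](C)(C)C(C)(C)C
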